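(The rate constants are invented; what happens was integrated by code.)

The easy step to look at first is the dissolving: solid substrate passes into solution as starting material, and starting material turns into intermediate.

    starting material → intermediate (k1 = 0.0049 /s)
    intermediate → target (k2 = 0.0021 /s)
    crystals ⇌ target, rate k3*(cs3 - [target]) while solid is left; crystals form when [target] > cs3 (cs3 = 19 mM, k3 = 0.48 /s)
    starting material + intermediate → side product (k4 = 0.28 /M/s)
    solid substrate ⇌ starting material, rate k5*(cs5 - [starting material]) while solid is left; crystals form when [starting material] > cs5 (cs5 = 3.1 mM, k5 = 0.0094 /s)

solid substrate 38 mM; time 10 min

- percentages count the solid substrate that a species holds: one side product counts as two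
- target is meant together with its crystals
- solid, in amounts per volume of the solution: crystals, solid substrate
- at the start none of the solid substrate is in solution
- run time (flask): 10 min

- birch: doubling the solubility in step 5, all else as stated
- cedar: doubling the dissolution coefficient of step 3, all else as stated
- oak: doubling the dissolution coefficient of step 5, all else as stated
- maple: doubling the solubility in step 3, all else as stated

- how much target and crystals together there is at 10 min, in percent of the solid substrate charged
- the change that raises the amount of target and crystals together at 10 min, in percent of the solid substrate charged most ("none" if none brings more than 2 percentage points) (birch / cedar / oak / maple / none)
- amount of target and crystals together at 10 min, in percent of the solid substrate charged, after cedar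

I reckon clock by clock. While solid is left, dissolved starting material climbs to the plateau, the level at which dissolving into solution equals conversion to intermediate: 2.04 mM, the dissolution coefficient times the solubility, over that coefficient plus the rate constant of conversion. Its clock, one over that sum, is 1.17 min, shorter than the run, so after that clock I take intermediate as fed at a steady 0.599 mM/min. With starting material held there, its reaction with intermediate is pseudo-first-order, and intermediate is lost at 0.160 /min. The clock of intermediate, 6.24 min, is slower than the plateau's, and intermediate climbs towards 3.74 mM. The solid has the longest clock: at this feed the charge lasts 63.4 min, longer than the clock of intermediate and the run, so I expect solid to stay through the run. Counting from the end of the first clock, 8.83 min remain, and integrating intermediate gives target 1.94 mM, below the solubility of 19 mM. That makes 5.09%. With target below that solubility I expect no crystals, so cedar leaves 5.09%, and maple, which raises that solubility, leaves the same figure. I take target in proportion to the plateau, which birch lifts to 4.08 mM and oak to 2.46 mM, so my choice is birch.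

The forecast says 5%, birch as the best change and 5% after cedar, with the words “Birch nearly doubles starting material”. The simulation gives 5.06%, birch with a gain of 4.2 percentage points against 1.4 points for oak, and 5.06% after cedar.

The plateau is 5.36% of the charge, and this flask reads 5.16% of starting material at 5.00 min and 5.11% at 10.0 min, with crystals at 0%. The neighbouring flask, left until 40 min, still holds 27.1% as solid and reads 5.01% of starting material. The same reckoning on it gives target 40.4%. That flask reads 38.8% of target, with crystals at 0%.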